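**Retrosynthetic overview**

1. Target ⇐ BCl3 cleavage of six isopropyl ethers ⇐ Suzuki coupling of an exocyclic (E)-alkenyl boronate with 4-bromo-2-methoxyphenol (ring D, from catechol) ⇐ boron-Wittig olefination of a (2S,3S)-2,3-diaryl-indan-1-one.
2. Indanone ⇐ catalytic enantioselective Friedel–Crafts conjugate addition of 1,3-diisopropoxybenzene (ring B) to a 2-aryl-4,6-diisopropoxy-indenone; this sets C3, and C2 follows by equilibration to trans.
3. Indenone ⇐ BF3-induced 1,2-acyl shift of a trans-chalcone epoxide (the aroyl carbon C1 migrates onto the carbon that carries ring C), then Friedel–Crafts cyclodehydration onto ring A.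
4. Epoxy ketone ⇐ Darzens condensation of 3,5-diisopropoxybenzaldehyde with the matching α-chloroketone; aldehyde (aryllithium, DMF) and chloroketone (aryl Grignard reagent, chloro-Weinreb amide) both ⇐ 1-bromo-3,5-diisopropoxybenzene ⇐ resorcinol (O-isopropylation, C–H borylation/bromination).
5. Ring order: the four benzene rings are bought (resorcinol three times, catechol once); the only ring built is the five-membered ring, closed right after the acyl shift.

Assumption: the sense of induction of the new step is taken as drawn; if the (S,S) acid gives the (2R,3R) ketone, the (R,R) acid is used.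

**Route**

Step 1
Reactants: 1 resorcinol
Product: 2 1,3-diisopropoxybenzene
Conditions: 2-bromopropane (3 equiv), K2CO3 (3 equiv), DMF, 70 °C
Reagents that add atoms: 2-bromopropane CC(C)Br
Why: Williamson ether synthesis on both phenols; isopropyl ethers survive the organometallic, Lewis-acid and palladium steps and are later cleaved by BCl3 without loss of an aryl methyl ether.

Step 2
Reactants: 2 1,3-diisopropoxybenzene
Product: 4 1-bromo-3,5-diisopropoxybenzene, via pinacol boronate 3 (not isolated)
Conditions: [Ir(OMe)(cod)]2 (1 mol%), 4,4'-di-tert-butyl-2,2'-bipyridine (2 mol%), B2pin2 (1.0 equiv), THF, 80 °C; evaporate; CuBr2 (3 equiv), MeOH/H2O 1:1, 80 °C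
Reagents that add atoms: copper dibromide [Cu+2].[Br-].[Br-]
Why: Iridium-catalysed C–H borylation is sterically controlled and takes only the C5–H that has no ortho substituent, and CuBr2 then replaces boron by bromine at the same carbon (one-pot meta-halogenation).

Step 3
Reactants: 4 1-bromo-3,5-diisopropoxybenzene
Product: 6 3,5-diisopropoxybenzaldehyde, via aryllithium 5 (not isolated)
Conditions: n-BuLi (1.05 equiv), THF, −78 °C; DMF (1.5 equiv), −78 → 0 °C; then H2O
Reagents that add atoms: N,N-dimethylformamide CN(C)C=O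
Why: Bromine–lithium exchange, which at −78 °C is much faster than ortho-lithiation, followed by Bouveault formylation with DMF.

Step 4
Reactants: 4 1-bromo-3,5-diisopropoxybenzene; 7 2-chloro-N-methoxy-N-methylacetamide; 6 3,5-diisopropoxybenzaldehyde
Product: 10 rac-trans-(3,5-diisopropoxyphenyl)[3-(3,5-diisopropoxyphenyl)oxiran-2-yl]methanone, via arylmagnesium bromide 8 (not isolated), via chloroketone 9 (not isolated)
Conditions: Mg turnings (1.2 equiv), THF, 23 → 45 °C; 7 (1.0 equiv), 0 °C, 1 h; 1 M HCl, separate, dry the organic layer; this solution added to 6 (1.0 equiv) and NaOMe (1.3 equiv) in MeOH, 0 → 23 °C; then H2O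
Reagents that add atoms: none
Why: Magnesium inserts into the aryl bromide and the Grignard reagent acylates the N-methoxy-N-methylamide without touching its C–Cl bond, stopping at the chelated adduct (Weinreb ketone synthesis); dilute acid releases the α-chloroketone and washes out the amine, and methoxide then drives a Darzens condensation with 6 (aldol addition, then intramolecular SN2) to the trans epoxide, whose racemic form suffices because both epoxide stereocentres are erased in step 5.

Step 5
Reactants: 10 rac-trans epoxy ketone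
Product: 12 2-(3,5-diisopropoxyphenyl)-4,6-diisopropoxy-1H-inden-1-one, via keto aldehyde 11 (not isolated)
Conditions: BF3·OEt2 (1.5 equiv), CH2Cl2 (0.02 M), 0 °C, 30 min; then MsOH (5 equiv), 0 → 23 °C
Reagents that add atoms: none
Why: BF3 opens the epoxide at the benzylic carbon and the aroyl group shifts to it (House–Meinwald rearrangement of an α,β-epoxy ketone, a cationic 1,2-acyl shift), which joins C1 to the ring C-bearing carbon (C2) and frees the old α-carbon as the formyl carbon C3; MsOH then closes the five-membered ring by intramolecular Friedel–Crafts hydroxyalkylation at the ring A carbon ortho and para to the two isopropoxy groups and dehydrates to the indenone.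

Step 6
Reactants: 12 2-(3,5-diisopropoxyphenyl)-4,6-diisopropoxy-1H-inden-1-one; 2 1,3-diisopropoxybenzene
Product: 13 (2S,3S)-3-(2,4-diisopropoxyphenyl)-2-(3,5-diisopropoxyphenyl)-4,6-diisopropoxy-2,3-dihydro-1H-inden-1-one (2,3-trans)
Conditions: 2 (3.0 equiv), chiral imidodiphosphorimidate acid (S,S)-HN[P(=NSO2CF3)(O2C20H10Ar2)]2 (O2C20H10Ar2 = 3,3'-Ar2-1,1'-binaphthalene-2,2'-diolate, Ar = 3,5-(CF3)2C6H3; 5 mol%), CHCl3, −30 °C, 72 h; then DBU (10 mol%), 23 °C, 1 h
Reagents that add atoms: none
Why: Proposed new method: the confined strong chiral acid protonates the indenone carbonyl to a 1-hydroxyindenylium ion, stabilised by the 4- and 6-alkoxy groups and held as a contact ion pair inside the chiral anion, so that C4 of arene 2 attacks one face of the cationic C3 (setting C3 as S) and rearomatises, after which the enol tautomerises and C2, being α to the ketone, equilibrates to the more stable 2,3-trans ketone (C2 as S); the closest known reaction types are imidodiphosphorimidate-catalysed asymmetric Friedel–Crafts reactions of alkoxybenzenes with cationic electrophiles and chiral-acid-catalysed Friedel–Crafts conjugate additions of indoles to enones.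

Step 7
Reactants: 13 (2S,3S)-trans ketone
Product: 14 2-{(E)-[(2S,3S)-3-(2,4-diisopropoxyphenyl)-2-(3,5-diisopropoxyphenyl)-4,6-diisopropoxy-2,3-dihydro-1H-inden-1-ylidene]methyl}-4,4,5,5-tetramethyl-1,3,2-dioxaborolane
Conditions: bis[(pinacolato)boryl]methane (1.5 equiv), lithium 2,2,6,6-tetramethylpiperidide (1.4 equiv), THF, 0 °C, 10 min; then 13, −78 → 23 °C; then H2O
Reagents that add atoms: bis[(pinacolato)boryl]methane CC1(C)OB(CB2OC(C)(C)C(C)(C)O2)OC1(C)C
Why: Boron-Wittig olefination, in which the boron-stabilised carbanion adds to the ketone and syn B–O elimination gives the alkenyl boronate with the remaining boryl group on the C2 side, away from the peri C7–H of ring A (E); C2 and C3 are untouched, since any enolate formed returns the trans ketone on work-up.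

Step 8
Reactants: 15 catechol
Product: 16 2-methoxyphenol (guaiacol)
Conditions: MeI (1.0 equiv), K2CO3 (1.0 equiv), acetone, 56 °C
Reagents that add atoms: iodomethane CI
Why: Williamson mono-O-methylation with one equivalent of MeI; the mono-ether is freed from catechol by a water wash and from the dimethyl ether by extraction into aqueous NaOH.

Step 9
Reactants: 16 2-methoxyphenol
Product: 17 4-bromo-2-methoxyphenol
Conditions: N-bromosuccinimide (1.0 equiv), MeCN, −10 → 0 °C
Reagents that add atoms: N-bromosuccinimide O=C1CCC(=O)N1Br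
Why: Electrophilic aromatic bromination; the free hydroxyl is the stronger director, so bromine enters para to OH.

Step 10
Reactants: 14 (E)-alkenyl pinacol boronate; 17 4-bromo-2-methoxyphenol
Product: 18 4-{(E)-[(2S,3S)-3-(2,4-diisopropoxyphenyl)-2-(3,5-diisopropoxyphenyl)-4,6-diisopropoxy-2,3-dihydro-1H-inden-1-ylidene]methyl}-2-methoxyphenol
Conditions: Pd(dppf)Cl2 (5 mol%), K3PO4 (3 equiv), 1,4-dioxane/H2O 5:1, 80 °C
Reagents that add atoms: none
Why: Suzuki–Miyaura coupling proceeds with retention of alkene geometry and tolerates the free phenol; no stereocentre is touched.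

Step 11
Reactants: 18 hexa-isopropyl ether
Product: 19 4-{(E)-[(2S,3S)-3-(2,4-dihydroxyphenyl)-2-(3,5-dihydroxyphenyl)-4,6-dihydroxy-2,3-dihydro-1H-inden-1-ylidene]methyl}-2-methoxyphenol (CNP0122890.1)
Conditions: BCl3 (1 M in CH2Cl2, 12 equiv), CH2Cl2, −78 → 0 °C; then H2O
Reagents that add atoms: none
Why: BCl3 cleaves the six secondary alkyl aryl ethers at low temperature while the aryl methyl ether is inert there (Lewis-acid ether cleavage); at or below 0 °C the exocyclic alkene does not migrate into the ring, so C2, C3 and the (E) geometry are kept.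

**Compound list**

1 | resorcinol | Oc1cccc(O)c1 | starting material
2 | 1,3-diisopropoxybenzene | CC(C)Oc1cccc(OC(C)C)c1 | intermediate
3 | 2-(3,5-diisopropoxyphenyl)-4,4,5,5-tetramethyl-1,3,2-dioxaborolane (not isolated) | CC(C)Oc1cc(OC(C)C)cc(c1)B1OC(C)(C)C(C)(C)O1 | intermediate
4 | 1-bromo-3,5-diisopropoxybenzene | CC(C)Oc1cc(Br)cc(OC(C)C)c1 | intermediate
5 | (3,5-diisopropoxyphenyl)lithium (not isolated) | [Li]c1cc(OC(C)C)cc(OC(C)C)c1 | intermediate
6 | 3,5-diisopropoxybenzaldehyde | CC(C)Oc1cc(C=O)cc(OC(C)C)c1 | intermediate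
7 | 2-chloro-N-methoxy-N-methylacetamide | CON(C)C(=O)CCl | starting material
8 | (3,5-diisopropoxyphenyl)magnesium bromide (not isolated) | Br[Mg]c1cc(OC(C)C)cc(OC(C)C)c1 | intermediate
9 | 2-chloro-1-(3,5-diisopropoxyphenyl)ethan-1-one (not isolated) | CC(C)Oc1cc(cc(OC(C)C)c1)C(=O)CCl | intermediate
10 | rac-(3,5-diisopropoxyphenyl)[(2R*,3S*)-3-(3,5-diisopropoxyphenyl)oxiran-2-yl]methanone (trans; racemate, one enantiomer drawn) | CC(C)Oc1cc(cc(OC(C)C)c1)C(=O)[C@@H]1O[C@H]1c1cc(OC(C)C)cc(OC(C)C)c1 | intermediate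
11 | 2,3-bis(3,5-diisopropoxyphenyl)-3-oxopropanal (racemic, largely enol; not isolated) | CC(C)Oc1cc(cc(OC(C)C)c1)C(=O)C(C=O)c1cc(OC(C)C)cc(OC(C)C)c1 | intermediate
12 | 2-(3,5-diisopropoxyphenyl)-4,6-diisopropoxy-1H-inden-1-one | O=C1C(=Cc2c1cc(OC(C)C)cc2OC(C)C)c1cc(OC(C)C)cc(OC(C)C)c1 | intermediate
13 | (2S,3S)-3-(2,4-diisopropoxyphenyl)-2-(3,5-diisopropoxyphenyl)-4,6-diisopropoxy-2,3-dihydro-1H-inden-1-one | O=C1c2cc(OC(C)C)cc(OC(C)C)c2[C@H](c2ccc(OC(C)C)cc2OC(C)C)[C@H]1c1cc(OC(C)C)cc(OC(C)C)c1 | intermediate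
14 | (E)-alkenyl pinacol boronate of 13 (exocyclic C1=CH–B, boron trans to ring A; 2S,3S) | CC1(C)OB(/C=C2/c3cc(OC(C)C)cc(OC(C)C)c3[C@H](c3ccc(OC(C)C)cc3OC(C)C)[C@H]2c2cc(OC(C)C)cc(OC(C)C)c2)OC1(C)C | intermediate
15 | catechol | Oc1ccccc1O | starting material
16 | 2-methoxyphenol | COc1ccccc1O | intermediate
17 | 4-bromo-2-methoxyphenol | COc1cc(Br)ccc1O | intermediate
18 | hexa-isopropyl ether of the target (E; 2S,3S; ring D phenol free) | COc1cc(/C=C2/c3cc(OC(C)C)cc(OC(C)C)c3[C@H](c3ccc(OC(C)C)cc3OC(C)C)[C@H]2c2cc(OC(C)C)cc(OC(C)C)c2)ccc1O | intermediate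
19 | CNP0122890.1 (E; 2S,3S; 2,3-trans) | COc1cc(/C=C2/c3cc(O)cc(O)c3[C@H](c3ccc(O)cc3O)[C@H]2c2cc(O)cc(O)c2)ccc1O | target

**Step count and risks**

Total step count: 11. Longest linear sequence: 9 steps (steps 1, 2, 3, 4, 5, 6, 7, 10, 11).

The step most likely to fail is step 6, the new reaction. C3 is flanked by the peri isopropoxy group and the C2 aryl group, so the addition may be slow, and the enantioselectivity is unproven. The fallback uses known chemistry and sets out from 12 and 2. BF3·OEt2 (1.2 equiv) in CH2Cl2 at −20 °C promotes the racemic Friedel–Crafts conjugate addition, and DBU equilibration gives the racemic trans ketone. This is a 1:1 mixture of 13 and (2R,3R)-3-(2,4-diisopropoxyphenyl)-2-(3,5-diisopropoxyphenyl)-4,6-diisopropoxy-2,3-dihydro-1H-inden-1-one F1. Preparative supercritical-fluid chromatography on an amylose tris(3,5-dimethylphenylcarbamate) phase separates the two, and the route is rejoined at 13.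

The second is step 7. The ketone is hindered and its C2–H is acidic, so enolisation can outrun addition, and the E/Z ratio is not secured. The fallback sets out from 13 and 17 and replaces olefination plus coupling by a benzyl addition and dehydration. Phenol 17 is O-alkylated (2-bromopropane, K2CO3, DMF) to 4-bromo-1-isopropoxy-2-methoxybenzene F2. n-BuLi at −78 °C gives (4-isopropoxy-3-methoxyphenyl)lithium F3, which is quenched with paraformaldehyde to (4-isopropoxy-3-methoxyphenyl)methanol F4. Concentrated HCl gives 4-(chloromethyl)-1-isopropoxy-2-methoxybenzene F5, and magnesium in THF gives (4-isopropoxy-3-methoxybenzyl)magnesium chloride F6. F6 is premixed with CeCl3 to suppress enolisation and added to 13, giving (2S,3S)-3-(2,4-diisopropoxyphenyl)-2-(3,5-diisopropoxyphenyl)-4,6-diisopropoxy-1-(4-isopropoxy-3-methoxybenzyl)-2,3-dihydro-1H-inden-1-ol F7 as a mixture at C1. Catalytic p-TsOH in toluene at 23 °C, stopped as soon as F7 is consumed so that the alkene does not migrate into the ring, dehydrates F7 to the (E)-benzylidene, the hepta-isopropyl ether of the target F8. BCl3 as in step 11 then gives the target, so this fallback rejoins the route at 19.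

The third is step 5. The benzylic cation can take other paths (fluorohydrin, hydride shift to a 1,2-diketone), and the electron-rich indenone can oligomerise in acid. The fallback keeps a 1,2-shift but uses an oxidative aryl migration, and it sets out from 4 and 6. Aryllithium 5 (from 4 and n-BuLi, as in step 3) is acylated with N-methoxy-N-methylacetamide to 1-(3,5-diisopropoxyphenyl)ethan-1-one F9. Claisen–Schmidt condensation of F9 with 6 (NaOH, EtOH) gives (E)-1,3-bis(3,5-diisopropoxyphenyl)prop-2-en-1-one F10. Tl(NO3)3·3H2O in MeOH/HC(OMe)3 effects the oxidative 1,2-aryl shift to 1,2-bis(3,5-diisopropoxyphenyl)-3,3-dimethoxypropan-1-one F11. MsOH in CH2Cl2 cyclises F11 with loss of methanol, and the route is rejoined at 12.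

**Further compounds**

F1 | step 6 | (2R,3R)-3-(2,4-diisopropoxyphenyl)-2-(3,5-diisopropoxyphenyl)-4,6-diisopropoxy-2,3-dihydro-1H-inden-1-one | O=C1c2cc(OC(C)C)cc(OC(C)C)c2[C@@H](c2ccc(OC(C)C)cc2OC(C)C)[C@@H]1c1cc(OC(C)C)cc(OC(C)C)c1
F2 | step 7 | 4-bromo-1-isopropoxy-2-methoxybenzene | COc1cc(Br)ccc1OC(C)C
F3 | step 7 | (4-isopropoxy-3-methoxyphenyl)lithium | COc1cc([Li])ccc1OC(C)C
F4 | step 7 | (4-isopropoxy-3-methoxyphenyl)methanol | COc1cc(CO)ccc1OC(C)C
F5 | step 7 | 4-(chloromethyl)-1-isopropoxy-2-methoxybenzene | COc1cc(CCl)ccc1OC(C)C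
F6 | step 7 | (4-isopropoxy-3-methoxybenzyl)magnesium chloride | COc1cc(C[Mg]Cl)ccc1OC(C)C
F7 | step 7 | (2S,3S)-3-(2,4-diisopropoxyphenyl)-2-(3,5-diisopropoxyphenyl)-4,6-diisopropoxy-1-(4-isopropoxy-3-methoxybenzyl)-2,3-dihydro-1H-inden-1-ol (C1 epimers) | COc1cc(CC2(O)c3cc(OC(C)C)cc(OC(C)C)c3[C@H](c3ccc(OC(C)C)cc3OC(C)C)[C@H]2c2cc(OC(C)C)cc(OC(C)C)c2)ccc1OC(C)C
F8 | step 7 | hepta-isopropyl ether of the target (E; 2S,3S) | COc1cc(/C=C2/c3cc(OC(C)C)cc(OC(C)C)c3[C@H](c3ccc(OC(C)C)cc3OC(C)C)[C@H]2c2cc(OC(C)C)cc(OC(C)C)c2)ccc1OC(C)C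
F9 | step 5 | 1-(3,5-diisopropoxyphenyl)ethan-1-one | CC(=O)c1cc(OC(C)C)cc(OC(C)C)c1
F10 | step 5 | (E)-1,3-bis(3,5-diisopropoxyphenyl)prop-2-en-1-one | CC(C)Oc1cc(cc(OC(C)C)c1)C(=O)/C=C/c1cc(OC(C)C)cc(OC(C)C)c1
F11 | step 5 | 1,2-bis(3,5-diisopropoxyphenyl)-3,3-dimethoxypropan-1-one (racemic) | COC(OC)C(c1cc(OC(C)C)cc(OC(C)C)c1)C(=O)c1cc(OC(C)C)cc(OC(C)C)c1
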